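The route rests on a De Mayo disconnection of the quaternary carbon C8, which carries the methyl group and the ring oxygen of the tetrahydrofuran-3-one (O, C8, C9, C10, C11) and sits between the C7–C6 and C9–C10 ketone arms (a 1,5-diketone). One irradiation of a 1,3-diketone whose C11 oxygen bears an isopropenyl group forms C8–C9 and C6–C7, closes the furanone, sets C8 against C11 and, after retro-aldol opening of the cyclobutanol, frees the C6 ketone. The precursor is a chiral-pool C5–C13 heptane-2,4-dione, silyl-capped at both ends. Alkylation, Z-selective olefination and a chromium-mediated ring closure then add C1–C4 and C14.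

Key step: step 7

Remark: the carbocycle numbering of the target (C1 = CH bearing isopropenyl, O bridging C8 and C11) is used for all intermediates, and (R)-BINAP is assumed to give the (R)-lactone in the rhodium step by the usual facial model for cyclic enones and lactones (the antipodal ligand would be used otherwise).

Step 1
Reactants: 1 hydroxyacetone (1-hydroxypropan-2-one)
Product: 2 1-[(tert-butyldimethylsilyl)oxy]propan-2-one
Conditions: TBSCl, imidazole, CH2Cl2, 0 °C to rt
Reagents that add atoms: tert-butyldimethylsilyl chloride CC(C)(C)[Si](C)(C)Cl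
Why: Imidazole-promoted silylation of the primary alcohol gives an ether that survives amide bases and, unlike a benzylic ether, offers the neighbouring ketone no hydrogen to abstract under light.

Step 2
Reactants: 3 (R)-3-hydroxydihydrofuran-2(3H)-one
Product: 4 (R)-2,4-dihydroxy-N-methoxy-N-methylbutanamide
Conditions: MeNH(OMe)·HCl, AlMe3, CH2Cl2, 0 °C to rt; aq. potassium sodium tartrate
Reagents that add atoms: N,O-dimethylhydroxylamine hydrochloride CNOC.Cl
Why: Weinreb aminolysis of the lactone with the aluminium amide opens the ring without touching the C11 stereocentre and exposes the C13 hydroxyl before any acid-labile group is present.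

Step 3
Reactants: 4 (R)-2,4-dihydroxy-N-methoxy-N-methylbutanamide
Product: 5 (R)-4-[(tert-butyldiphenylsilyl)oxy]-2-hydroxy-N-methoxy-N-methylbutanamide
Conditions: TBDPSCl (1.05 equiv), imidazole, CH2Cl2, 0 °C
Reagents that add atoms: tert-butyldiphenylsilyl chloride CC(C)(C)[Si](Cl)(c1ccccc1)c1ccccc1
Why: Silylation with a bulky chlorosilane selects the primary C13 hydroxyl over the hindered secondary C11 hydroxyl, and the resulting TBDPS ether should later outlast the fluoride that removes the TBS group.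

Step 4
Reactants: 5 (R)-4-[(tert-butyldiphenylsilyl)oxy]-2-hydroxy-N-methoxy-N-methylbutanamide; 6 2-methoxypropene
Product: 7 (R)-4-[(tert-butyldiphenylsilyl)oxy]-N-methoxy-2-[(2-methoxypropan-2-yl)oxy]-N-methylbutanamide
Conditions: PPTS (cat.), CH2Cl2, 0 °C; Et3N quench, concentrate
Reagents that add atoms: none
Why: Acid-catalysed addition of the secondary alcohol to the enol ether (mixed ketal formation) is fast and leaves the stereocentre and the silyl ether untouched.

Step 5
Reactants: 7 (R)-4-[(tert-butyldiphenylsilyl)oxy]-N-methoxy-2-[(2-methoxypropan-2-yl)oxy]-N-methylbutanamide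
Product: 8 (R)-4-[(tert-butyldiphenylsilyl)oxy]-N-methoxy-N-methyl-2-(prop-1-en-2-yloxy)butanamide
Conditions: Me3SiOTf, Et3N, CH2Cl2, 0 °C to rt; aq. NaHCO3
Reagents that add atoms: none
Why: Silyl triflate and amine eliminate the mixed ketal to the enol ether, a reaction type used for isopropenyl ethers of secondary alcohols, with the more basic and less hindered methoxy group leaving as methoxytrimethylsilane and the basic medium protecting C11 from epimerisation.

Step 6
Reactants: 2 1-[(tert-butyldimethylsilyl)oxy]propan-2-one; 8 (R)-4-[(tert-butyldiphenylsilyl)oxy]-N-methoxy-N-methyl-2-(prop-1-en-2-yloxy)butanamide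
Product: 10 (R)-1-[(tert-butyldimethylsilyl)oxy]-7-[(tert-butyldiphenylsilyl)oxy]-5-(prop-1-en-2-yloxy)heptane-2,4-dione, via lithium enolate 9 (not isolated)
Conditions: LiN(i-Pr)2 (2.0 equiv), 2 (2.1 equiv), THF, −78 °C; then 8, −78 to −20 °C; aq. NaH2PO4/Na2HPO4 (pH 7)
Reagents that add atoms: none
Why: Kinetic deprotonation of the methyl group and Claisen-type acylation by the Weinreb amide give the 1,3-diketone once the chelated adduct collapses on neutral work-up, and because C13 is already capped no hydroxyl can add to the enol ether.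

Step 7
Reactants: 10 (R)-1-[(tert-butyldimethylsilyl)oxy]-7-[(tert-butyldiphenylsilyl)oxy]-5-(prop-1-en-2-yloxy)heptane-2,4-dione
Product: 12 (2R,5R)-5-{3-[(tert-butyldimethylsilyl)oxy]-2-oxopropyl}-2-{2-[(tert-butyldiphenylsilyl)oxy]ethyl}-5-methyldihydrofuran-3(2H)-one, via cyclobutanol photoadduct 11 (not isolated)
Conditions: hν (medium-pressure Hg lamp, Pyrex, > 290 nm), degassed cyclohexane (5 mM), base-washed vessel, 10 °C; then rt
Reagents that add atoms: none
Why: Excitation of the chelated enol of the 1,3-diketone lets C9 bond to the oxygen-bearing carbon C8 of the tethered isopropenyl ether in a 5-exo closure that creates the O–C8–C9–C10–C11 ring, the C6/C7 1,4-diradical then collapses to the cis-fused cyclobutanol 11 (a 6-hydroxy-2-oxabicyclo[3.2.0]heptan-4-one), and this strained beta-hydroxy ketone opens by retro-aldol cleavage of C6–C9 to unveil the C6 ketone and the 1,5-diketone. The closest known reaction type is the intramolecular De Mayo reaction, supported by the straight 1,5-closure of 1,6-dien-3-ones to bicyclo[3.2.0]heptan-2-ones and by intermolecular De Mayo additions to enol ethers; what is new here is only the substrate, with the alkene attached through the alpha-oxygen. Regiochemistry should be secured twice, because the three-atom tether (C10, C11, O) favours the five-membered ring and the head-to-tail preference of excited enones for electron-rich alkenes also joins C9 to the alkoxy carbon. C8, the only new stereocentre, is set relative to C11 (from the chiral pool) by the C12 chain, made bulky by its TBDPS ether, taking the convex face of the bicycle anti to C6 and C7, which leaves C7 trans to C12 (8R); if the other enol tautomer reacts through a 2-oxabicyclo[2.1.1]hexane, the same avoidance of the acyl-bearing bridge again puts the ketone arm trans to C12. The step needs cycloaddition to outrun acid-promoted hydrolysis or cyclisation of the enol ether and secondary photoreactions, which the design answers with acid-free, base-washed conditions, silyl ethers that offer the ketones no abstractable hydrogen, a C13 oxygen capped before the enol ether exists, and irradiation before any enoate or beta,gamma-unsaturated ketone is present.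

Step 8
Reactants: 12 (2R,5R)-5-{3-[(tert-butyldimethylsilyl)oxy]-2-oxopropyl}-2-{2-[(tert-butyldiphenylsilyl)oxy]ethyl}-5-methyldihydrofuran-3(2H)-one
Product: 13 (2R,5R)-2-{2-[(tert-butyldiphenylsilyl)oxy]ethyl}-5-(3-hydroxy-2-oxopropyl)-5-methyldihydrofuran-3(2H)-one
Conditions: HF·pyridine, pyridine, THF, 0 °C
Reagents that add atoms: none
Why: Fluoride-mediated desilylation is faster for the primary TBS ether next to the ketone than for the TBDPS ether, and the buffered, non-basic medium should leave both beta-alkoxy ketones closed.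

Step 9
Reactants: 13 (2R,5R)-2-{2-[(tert-butyldiphenylsilyl)oxy]ethyl}-5-(3-hydroxy-2-oxopropyl)-5-methyldihydrofuran-3(2H)-one
Product: 15 (2R,5S)-2-{2-[(tert-butyldiphenylsilyl)oxy]ethyl}-5-(3-iodo-2-oxopropyl)-5-methyldihydrofuran-3(2H)-one, via mesylate 14 (not isolated)
Conditions: MsCl, Et3N, CH2Cl2, −30 °C; then NaI, acetone, rt, dark
Reagents that add atoms: methanesulfonyl chloride CS(=O)(=O)Cl (retained in 14 only); sodium iodide [Na+].[I-]
Why: Sulfonylation followed by Finkelstein displacement at a primary carbon activated by the adjacent carbonyl gives the alpha-iodo ketone without phosphines that attack such halides, the change of the C8 descriptor being only a matter of priority.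

Step 10
Reactants: 15 (2R,5S)-2-{2-[(tert-butyldiphenylsilyl)oxy]ethyl}-5-(3-iodo-2-oxopropyl)-5-methyldihydrofuran-3(2H)-one; 16 methyl 2-[bis(2,2,2-trifluoroethoxy)phosphoryl]acetate
Product: 18 methyl 2-[bis(2,2,2-trifluoroethoxy)phosphoryl]-5-[(2R,5R)-5-{2-[(tert-butyldiphenylsilyl)oxy]ethyl}-2-methyl-4-oxotetrahydrofuran-2-yl]-4-oxopentanoate (both C4 epimers), via sodium phosphonoacetate 17 (not isolated)
Conditions: 16 (1.3 equiv), NaH (1.25 equiv), THF, 0 °C; then 15, THF, −20 to 0 °C
Reagents that add atoms: none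
Why: SN2 alkylation of a stabilised phosphonoacetate carbanion by an alpha-halo ketone is fast at low temperature, and the weakly basic anion should not enolise the C6 ketone toward C7 and open the furanone.

Step 11
Reactants: 19 furan-2(5H)-one; 20 4,4,5,5-tetramethyl-2-(prop-1-en-2-yl)-1,3,2-dioxaborolane
Product: 21 (R)-4-(prop-1-en-2-yl)dihydrofuran-2(3H)-one
Conditions: [Rh(OH)(cod)]2 (3 mol %), (R)-BINAP (7 mol %), 20 (2.5 equiv), dioxane/H2O (10:1), 50 °C
Reagents that add atoms: none
Why: Rhodium/BINAP-catalysed asymmetric 1,4-addition of an alkenylboron reagent to an unsaturated lactone (Hayashi–Miyaura reaction) sets C1, the ligand enantiomer fixing the face of the butenolide that receives the isopropenyl group.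

Step 12
Reactants: 21 (R)-4-(prop-1-en-2-yl)dihydrofuran-2(3H)-one
Product: 22 (R)-3-(hydroxymethyl)-N-methoxy-N,4-dimethylpent-4-enamide
Conditions: MeNH(OMe)·HCl, AlMe3, CH2Cl2, 0 °C to rt; aq. potassium sodium tartrate
Reagents that add atoms: N,O-dimethylhydroxylamine hydrochloride CNOC.Cl
Why: Weinreb aminolysis opens the lactone to a C3 amide at the aldehyde-precursor level and a free C14 hydroxyl, and C1, which is not alpha to the carbonyl, cannot epimerise.

Step 13
Reactants: 22 (R)-3-(hydroxymethyl)-N-methoxy-N,4-dimethylpent-4-enamide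
Product: 23 (R)-3-(iodomethyl)-N-methoxy-N,4-dimethylpent-4-enamide
Conditions: I2, PPh3, imidazole, CH2Cl2, 0 °C
Reagents that add atoms: iodine [I][I]
Why: Appel-type iodination converts the primary alcohol into the iodide under neutral conditions that spare the 1,1-disubstituted alkene.

Step 14
Reactants: 23 (R)-3-(iodomethyl)-N-methoxy-N,4-dimethylpent-4-enamide
Product: 24 (R)-3-(iodomethyl)-4-methylpent-4-enal
Conditions: i-Bu2AlH (1.2 equiv), THF, −78 °C; aq. potassium sodium tartrate; used at once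
Reagents that add atoms: none
Why: Hydride reduction of a Weinreb amide stops at the chelated hemiaminal, which releases the aldehyde on work-up while the alkyl iodide and C1 are unaffected.

Step 15
Reactants: 18 methyl 2-[bis(2,2,2-trifluoroethoxy)phosphoryl]-5-[(2R,5R)-5-{2-[(tert-butyldiphenylsilyl)oxy]ethyl}-2-methyl-4-oxotetrahydrofuran-2-yl]-4-oxopentanoate; 24 (R)-3-(iodomethyl)-4-methylpent-4-enal
Product: 26 methyl (2Z,5R)-5-(iodomethyl)-6-methyl-2-{3-[(2R,5R)-5-{2-[(tert-butyldiphenylsilyl)oxy]ethyl}-2-methyl-4-oxotetrahydrofuran-2-yl]-2-oxopropyl}hepta-2,6-dienoate, via potassium phosphonate 25 (not isolated)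
Conditions: KN(SiMe3)2 (1.0 equiv), 18-crown-6, THF, −78 °C; then 24 (1.3 equiv), −78 °C; aq. NH4Cl at −78 °C
Reagents that add atoms: none
Why: In the Still–Gennari olefination the electron-poor bis(trifluoroethyl) phosphonate eliminates faster than its adducts equilibrate, which should place the ester cis to C2 (3Z), and forming the anion with exactly one equivalent of base at −78 °C keeps the ketones and the alkyl iodide out of play.

Step 16
Reactants: 26 methyl (2Z,5R)-5-(iodomethyl)-6-methyl-2-{3-[(2R,5R)-5-{2-[(tert-butyldiphenylsilyl)oxy]ethyl}-2-methyl-4-oxotetrahydrofuran-2-yl]-2-oxopropyl}hepta-2,6-dienoate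
Product: 27 methyl (2Z,5R)-2-{3-[(2R,5R)-5-(2-hydroxyethyl)-2-methyl-4-oxotetrahydrofuran-2-yl]-2-oxopropyl}-5-(iodomethyl)-6-methylhepta-2,6-dienoate
Conditions: HF·pyridine, pyridine, THF, 0 °C to rt
Reagents that add atoms: none
Why: Fluoride-mediated cleavage of the silyl ether in a buffered, non-basic medium should leave the Z-enoate, the acidic C5 methylene between alkene and ketone, and the primary iodide intact.

Step 17
Reactants: 27 methyl (2Z,5R)-2-{3-[(2R,5R)-5-(2-hydroxyethyl)-2-methyl-4-oxotetrahydrofuran-2-yl]-2-oxopropyl}-5-(iodomethyl)-6-methylhepta-2,6-dienoate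
Product: 28 methyl (2Z,5R)-5-(iodomethyl)-6-methyl-2-{3-[(2R,5R)-2-methyl-4-oxo-5-(2-oxoethyl)tetrahydrofuran-2-yl]-2-oxopropyl}hepta-2,6-dienoate
Conditions: Dess–Martin periodinane, CH2Cl2, rt; used crude
Reagents that add atoms: none
Why: Dess–Martin oxidation gives the C13 aldehyde without base, so the C11 oxygen is not lost by beta-elimination from the beta-alkoxy aldehyde.

Step 18
Reactants: 28 methyl (2Z,5R)-5-(iodomethyl)-6-methyl-2-{3-[(2R,5R)-2-methyl-4-oxo-5-(2-oxoethyl)tetrahydrofuran-2-yl]-2-oxopropyl}hepta-2,6-dienoate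
Product: 29 methyl (1S,3Z,8R,11R)-13-hydroxy-8-methyl-6,10-dioxo-1-(prop-1-en-2-yl)-8,11-epoxycyclotetradec-3-ene-4-carboxylate (both C13 epimers)
Conditions: CrCl2 (8 equiv), CoPc (cobalt phthalocyanine, 20 mol %), DMF, slow addition of 28 to 2 mM, rt to 40 °C
Reagents that add atoms: none
Why: Cobalt-catalysed formation of an alkylchromium reagent from the primary iodide and its addition to an aldehyde (the alkyl variant of the Nozaki–Hiyama–Kishi reaction, Takai–Utimoto conditions) is selective for aldehydes over ketones and esters, so under high dilution C14 should add only to C13 and close the 14-membered ring, the new carbinol centre being of no consequence.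

Step 19
Reactants: 29 methyl (1S,3Z,8R,11R)-13-hydroxy-8-methyl-6,10-dioxo-1-(prop-1-en-2-yl)-8,11-epoxycyclotetradec-3-ene-4-carboxylate
Product: 30 methyl (1S,3Z,8R,11R)-8-methyl-6,10,13-trioxo-1-(prop-1-en-2-yl)-8,11-epoxycyclotetradec-3-ene-4-carboxylate (target)
Conditions: Dess–Martin periodinane, CH2Cl2, 0 °C to rt
Reagents that add atoms: none
Why: Dess–Martin oxidation of the secondary alcohol installs the C13 ketone last and without base, which matters because the product can open at C11–O or C8–O and shift its C3–C4 alkene once base is present.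

Compound list
1 | hydroxyacetone (1-hydroxypropan-2-one) | CC(=O)CO | starting material
2 | 1-[(tert-butyldimethylsilyl)oxy]propan-2-one | CC(=O)CO[Si](C)(C)C(C)(C)C | intermediate
3 | (R)-3-hydroxydihydrofuran-2(3H)-one ((R)-alpha-hydroxy-gamma-butyrolactone) | O[C@@H]1CCOC1=O | starting material
4 | (R)-2,4-dihydroxy-N-methoxy-N-methylbutanamide | O[C@H](CCO)C(=O)N(C)OC | intermediate
5 | (R)-4-[(tert-butyldiphenylsilyl)oxy]-2-hydroxy-N-methoxy-N-methylbutanamide | O[C@H](CCO[Si](c1ccccc1)(c1ccccc1)C(C)(C)C)C(=O)N(C)OC | intermediate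
6 | 2-methoxypropene | COC(C)=C | starting material
7 | (R)-4-[(tert-butyldiphenylsilyl)oxy]-N-methoxy-2-[(2-methoxypropan-2-yl)oxy]-N-methylbutanamide | COC(C)(C)O[C@H](CCO[Si](c1ccccc1)(c1ccccc1)C(C)(C)C)C(=O)N(C)OC | intermediate
8 | (R)-4-[(tert-butyldiphenylsilyl)oxy]-N-methoxy-N-methyl-2-(prop-1-en-2-yloxy)butanamide | C=C(C)O[C@H](CCO[Si](c1ccccc1)(c1ccccc1)C(C)(C)C)C(=O)N(C)OC | intermediate
9 | lithium 3-[(tert-butyldimethylsilyl)oxy]prop-1-en-2-olate (kinetic enolate of 2, not isolated) | [Li+].[O-]C(=C)CO[Si](C)(C)C(C)(C)C | intermediate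
10 | (R)-1-[(tert-butyldimethylsilyl)oxy]-7-[(tert-butyldiphenylsilyl)oxy]-5-(prop-1-en-2-yloxy)heptane-2,4-dione (C5–C13 diketone, C11 R) | CC(C)(C)[Si](C)(C)OCC(=O)CC(=O)[C@@H](CCO[Si](c1ccccc1)(c1ccccc1)C(C)(C)C)OC(C)=C | intermediate
11 | (1R,3R,5S)-6-{[(tert-butyldimethylsilyl)oxy]methyl}-3-{2-[(tert-butyldiphenylsilyl)oxy]ethyl}-6-hydroxy-1-methyl-2-oxabicyclo[3.2.0]heptan-4-one (cis-fused, side chain anti to the cyclobutane, either C6 epimer, not isolated) | CC(C)(C)[Si](C)(C)OCC1(O)C[C@@]2(C)O[C@H](CCO[Si](c3ccccc3)(c3ccccc3)C(C)(C)C)C(=O)[C@@H]12 | intermediate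
12 | (2R,5R)-5-{3-[(tert-butyldimethylsilyl)oxy]-2-oxopropyl}-2-{2-[(tert-butyldiphenylsilyl)oxy]ethyl}-5-methyldihydrofuran-3(2H)-one (C8 R, C11 R) | CC(C)(C)[Si](C)(C)OCC(=O)C[C@]1(C)CC(=O)[C@@H](CCO[Si](c2ccccc2)(c2ccccc2)C(C)(C)C)O1 | intermediate
13 | (2R,5R)-2-{2-[(tert-butyldiphenylsilyl)oxy]ethyl}-5-(3-hydroxy-2-oxopropyl)-5-methyldihydrofuran-3(2H)-one | OCC(=O)C[C@]1(C)CC(=O)[C@@H](CCO[Si](c2ccccc2)(c2ccccc2)C(C)(C)C)O1 | intermediate
14 | 3-[(2R,5R)-5-{2-[(tert-butyldiphenylsilyl)oxy]ethyl}-2-methyl-4-oxotetrahydrofuran-2-yl]-2-oxopropyl methanesulfonate (not isolated) | CS(=O)(=O)OCC(=O)C[C@]1(C)CC(=O)[C@@H](CCO[Si](c2ccccc2)(c2ccccc2)C(C)(C)C)O1 | intermediate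
15 | (2R,5S)-2-{2-[(tert-butyldiphenylsilyl)oxy]ethyl}-5-(3-iodo-2-oxopropyl)-5-methyldihydrofuran-3(2H)-one (same spatial arrangement as 13) | ICC(=O)C[C@]1(C)CC(=O)[C@@H](CCO[Si](c2ccccc2)(c2ccccc2)C(C)(C)C)O1 | intermediate
16 | methyl 2-[bis(2,2,2-trifluoroethoxy)phosphoryl]acetate | COC(=O)CP(=O)(OCC(F)(F)F)OCC(F)(F)F | starting material
17 | sodium salt of 16 (phosphonoacetate carbanion, not isolated) | [Na+].COC(=O)[CH-]P(=O)(OCC(F)(F)F)OCC(F)(F)F | intermediate
18 | methyl 2-[bis(2,2,2-trifluoroethoxy)phosphoryl]-5-[(2R,5R)-5-{2-[(tert-butyldiphenylsilyl)oxy]ethyl}-2-methyl-4-oxotetrahydrofuran-2-yl]-4-oxopentanoate (both C4 epimers) | COC(=O)C(CC(=O)C[C@]1(C)CC(=O)[C@@H](CCO[Si](c2ccccc2)(c2ccccc2)C(C)(C)C)O1)P(=O)(OCC(F)(F)F)OCC(F)(F)F | intermediate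
19 | furan-2(5H)-one | O=C1OCC=C1 | starting material
20 | 4,4,5,5-tetramethyl-2-(prop-1-en-2-yl)-1,3,2-dioxaborolane (isopropenylboronic acid pinacol ester) | CC(=C)B1OC(C)(C)C(C)(C)O1 | starting material
21 | (R)-4-(prop-1-en-2-yl)dihydrofuran-2(3H)-one | C=C(C)[C@H]1CC(=O)OC1 | intermediate
22 | (R)-3-(hydroxymethyl)-N-methoxy-N,4-dimethylpent-4-enamide | C=C(C)[C@H](CO)CC(=O)N(C)OC | intermediate
23 | (R)-3-(iodomethyl)-N-methoxy-N,4-dimethylpent-4-enamide | C=C(C)[C@H](CI)CC(=O)N(C)OC | intermediate
24 | (R)-3-(iodomethyl)-4-methylpent-4-enal | C=C(C)[C@H](CI)CC=O | intermediate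
25 | potassium salt of 18 (phosphonate carbanion at C4, not isolated) | [K+].COC(=O)[C-](CC(=O)C[C@]1(C)CC(=O)[C@@H](CCO[Si](c2ccccc2)(c2ccccc2)C(C)(C)C)O1)P(=O)(OCC(F)(F)F)OCC(F)(F)F | intermediate
26 | methyl (2Z,5R)-5-(iodomethyl)-6-methyl-2-{3-[(2R,5R)-5-{2-[(tert-butyldiphenylsilyl)oxy]ethyl}-2-methyl-4-oxotetrahydrofuran-2-yl]-2-oxopropyl}hepta-2,6-dienoate | C=C(C)[C@H](CI)C/C=C(\C(=O)OC)CC(=O)C[C@]1(C)CC(=O)[C@@H](CCO[Si](c2ccccc2)(c2ccccc2)C(C)(C)C)O1 | intermediate
27 | methyl (2Z,5R)-2-{3-[(2R,5R)-5-(2-hydroxyethyl)-2-methyl-4-oxotetrahydrofuran-2-yl]-2-oxopropyl}-5-(iodomethyl)-6-methylhepta-2,6-dienoate | C=C(C)[C@H](CI)C/C=C(\C(=O)OC)CC(=O)C[C@]1(C)CC(=O)[C@@H](CCO)O1 | intermediate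
28 | methyl (2Z,5R)-5-(iodomethyl)-6-methyl-2-{3-[(2R,5R)-2-methyl-4-oxo-5-(2-oxoethyl)tetrahydrofuran-2-yl]-2-oxopropyl}hepta-2,6-dienoate | C=C(C)[C@H](CI)C/C=C(\C(=O)OC)CC(=O)C[C@]1(C)CC(=O)[C@@H](CC=O)O1 | intermediate
29 | methyl (1S,3Z,8R,11R)-13-hydroxy-8-methyl-6,10-dioxo-1-(prop-1-en-2-yl)-8,11-epoxycyclotetradec-3-ene-4-carboxylate (carbocycle numbering, both C13 epimers) | C=C(C)[C@H]1C/C=C(\C(=O)OC)CC(=O)C[C@]2(C)CC(=O)[C@@H](CC(O)C1)O2 | intermediate
30 | methyl (1S,3Z,8R,11R)-8-methyl-6,10,13-trioxo-1-(prop-1-en-2-yl)-8,11-epoxycyclotetradec-3-ene-4-carboxylate (carbocycle numbering) | C=C(C)[C@H]1C/C=C(\C(=O)OC)CC(=O)C[C@]2(C)CC(=O)[C@@H](CC(=O)C1)O2 | target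

Total step count: 19. Longest linear sequence: 14 steps (steps 2–10 and 15–19, from lactone 3).

Steps most likely to fail

Step 7. What may go wrong: crossed instead of straight closure, weak facial control at C8, or acid-triggered loss of the enol ether before light is absorbed. The fallback drops the tether and builds C8 stepwise. Setting out from ketal 7, acylation of enolate 9 as in step 6 should give the ketal-protected diketone F1. Irradiation of F1 through Pyrex with excess 2-methoxypropene 6 (intermolecular De Mayo reaction, head-to-tail) should pass through the cyclobutanol photoadduct F2 to the 8-methoxy 1,5-diketone F3. Camphorsulfonic acid in moist CH2Cl2 should then remove the ketal, eliminate methanol to the hydroxy enone F4 and close the C11 hydroxyl onto C8 by 5-exo oxa-Michael addition, which returns to the route at furanone 12. C8 is then set under thermodynamic control, and the unwanted epimer can be resubmitted to the same acid.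

Step 18. What may go wrong: the alkylchromium adds too slowly at high dilution, so that protonation at C14, oligomerisation or rearrangement of the C14 radical takes over. The fallback makes the C13–C14 bond between two molecules and closes the ring at C3=C4. Setting out from phosphonate 18, HF·pyridine should give the C13 alcohol F5 and Dess–Martin oxidation the phosphonate aldehyde F6. Aldehyde 24 is converted with HC(OMe)3 and PPTS into the iodo acetal F7. CrCl2 with catalytic CoPc in DMF should join F7 (in excess) to F6 as the open-chain carbinol F8, and PPTS in wet acetone should release the seco aldehyde F9. K2CO3 with 18-crown-6 in toluene under high dilution (intramolecular Still–Gennari olefination) should then close the ring to carbinol 29, where the route is rejoined before step 19.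

Step 6. What may go wrong: slow acylation of the enolate by the amide, or loss of the enol ether on work-up. The fallback reaches the diketone by aldol addition and oxidation. Setting out from amide 8, i-Bu2AlH at −78 °C should give the alpha-alkoxy aldehyde F10. Addition of enolate 9 at −78 °C should give the beta-hydroxy ketone F11 (either C10 epimer), and Dess–Martin periodinane buffered with pyridine the diketone 10, where the route is rejoined.

Further compounds
F1 | step 7 | (R)-1-[(tert-butyldimethylsilyl)oxy]-7-[(tert-butyldiphenylsilyl)oxy]-5-[(2-methoxypropan-2-yl)oxy]heptane-2,4-dione | CC(C)(C)[Si](C)(C)OCC(=O)CC(=O)[C@@H](CCO[Si](c1ccccc1)(c1ccccc1)C(C)(C)C)OC(C)(C)OC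
F2 | step 7 | cyclobutanol photoadduct of F1 and 6: 1-hydroxy-3-methoxy-3-methylcyclobutane with the siloxymethyl group on the carbinol carbon and the C10 acyl group on the adjacent ring carbon (isomer mixture) | CC(C)(C)[Si](C)(C)OCC1(O)CC(C)(OC)C1C(=O)[C@@H](CCO[Si](c2ccccc2)(c2ccccc2)C(C)(C)C)OC(C)(C)OC
F3 | step 7 | (7R)-1-[(tert-butyldimethylsilyl)oxy]-9-[(tert-butyldiphenylsilyl)oxy]-4-methoxy-7-[(2-methoxypropan-2-yl)oxy]-4-methylnonane-2,6-dione (both C8 epimers) | CC(C)(C)[Si](C)(C)OCC(=O)CC(C)(OC)CC(=O)[C@@H](CCO[Si](c1ccccc1)(c1ccccc1)C(C)(C)C)OC(C)(C)OC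
F4 | step 7 | (7R)-1-[(tert-butyldimethylsilyl)oxy]-9-[(tert-butyldiphenylsilyl)oxy]-7-hydroxy-4-methylnon-3-ene-2,6-dione (alkene isomers) | CC(C)(C)[Si](C)(C)OCC(=O)C=C(C)CC(=O)[C@H](O)CCO[Si](c1ccccc1)(c1ccccc1)C(C)(C)C
F5 | step 18 | methyl 2-[bis(2,2,2-trifluoroethoxy)phosphoryl]-5-[(2R,5R)-5-(2-hydroxyethyl)-2-methyl-4-oxotetrahydrofuran-2-yl]-4-oxopentanoate | COC(=O)C(CC(=O)C[C@]1(C)CC(=O)[C@@H](CCO)O1)P(=O)(OCC(F)(F)F)OCC(F)(F)F
F6 | step 18 | methyl 2-[bis(2,2,2-trifluoroethoxy)phosphoryl]-5-[(2R,5R)-2-methyl-4-oxo-5-(2-oxoethyl)tetrahydrofuran-2-yl]-4-oxopentanoate | COC(=O)C(CC(=O)C[C@]1(C)CC(=O)[C@@H](CC=O)O1)P(=O)(OCC(F)(F)F)OCC(F)(F)F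
F7 | step 18 | (R)-3-(iodomethyl)-5,5-dimethoxy-2-methylpent-1-ene | C=C(C)[C@H](CI)CC(OC)OC
F8 | step 18 | open-chain carbinol: C13 secondary alcohol (both epimers) bonded to C14, C3 as dimethyl acetal, C4 phosphonate (C1 as in 24, C8 R, C11 R) | COC(=O)C(CC(=O)C[C@]1(C)CC(=O)[C@@H](CC(O)C[C@H](CC(OC)OC)C(C)=C)O1)P(=O)(OCC(F)(F)F)OCC(F)(F)F
F9 | step 18 | seco aldehyde: as F8 with C3 as the free aldehyde | COC(=O)C(CC(=O)C[C@]1(C)CC(=O)[C@@H](CC(O)C[C@H](CC=O)C(C)=C)O1)P(=O)(OCC(F)(F)F)OCC(F)(F)F
F10 | step 6 | (R)-4-[(tert-butyldiphenylsilyl)oxy]-2-(prop-1-en-2-yloxy)butanal | C=C(C)O[C@H](CCO[Si](c1ccccc1)(c1ccccc1)C(C)(C)C)C=O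
F11 | step 6 | (5R)-1-[(tert-butyldimethylsilyl)oxy]-7-[(tert-butyldiphenylsilyl)oxy]-4-hydroxy-5-(prop-1-en-2-yloxy)heptan-2-one (both C10 epimers) | CC(C)(C)[Si](C)(C)OCC(=O)CC(O)[C@@H](CCO[Si](c1ccccc1)(c1ccccc1)C(C)(C)C)OC(C)=C
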